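The C19–C20 single bond at the centre of the all-E C16–C25 pentaene of the 28-membered lactone ring is the disconnection on which everything rests (C1 = lactone carbonyl, C27 = carbon on the ring oxygen). Both atoms are sp2 CH termini, so an intramolecular Stille coupling forges this bond at the end of the assembly. In one operation it closes the macrocycle and completes the sensitive pentaene with retention of every alkene geometry. Its precursor is an open-chain ester: a hexasilylated C1–C19 acid ending in an (E,E)-dienyl iodide, esterified with a C20–C27 (E,E,E)-trienylstannane alcohol. The acid comes from a 1,5-anti aldol union of two fragments, the alcohol from C2-symmetric (2R,3R)-2,3-epoxybutane.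

Key step: step 24

**Remarks before the steps**

- Locants C1–C27 are those of the macrolide chain throughout (C2 carries the ethyl group, C15 is the allylic carbinol, C26 and C27 carry the two methyl groups at the lactone terminus).
- Abbreviations: TBS = tert-butyldimethylsilyl, PMB = 4-methoxybenzyl, Ipc = isopinocampheyl; TBSO and PMBO in names denote the corresponding ethers.
- Assumption: the enantiomers of the chiral reagents in steps 1 and 2 are chosen by the accepted models for these allylations; should either deliver the antipode, its mirror-image form is used.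
- Compounds 1, 7, 11, 14, 28, 29 and 33 are taken to be commercial.

**Route**

Step 1
Reactants: 1 tetrahydro-2H-pyran-2-ol (lactol form of 5-hydroxypentanal)
Product: 2 (5S)-7-methyloct-7-ene-1,5-diol
Conditions: (+)-Ipc2BOMe [from (−)-α-pinene], 2-methylallylmagnesium chloride, Et2O, −78 °C to rt; then 1, −78 °C to rt; NaOH, H2O2
Reagents that add atoms: 2-methylallylmagnesium chloride, CC(=C)C[Mg]Cl
Why: Brown allylboration of the open hydroxy-aldehyde form of the lactol through a chair Zimmerman–Traxler transition state, in which the Ipc groups should direct the methallyl group to the Re face and set the C9 carbinol as (S).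

Step 2
Reactants: 2 (5S)-7-methyloct-7-ene-1,5-diol
Product: 4 (4S,8S)-2-methylundeca-1,10-diene-4,8-diol, via hydroxy aldehyde 3 (not isolated)
Conditions: [Ir(cod)Cl]2 (2.5 mol %), (R)-Cl,MeO-BIPHEP (5 mol %), 4-chloro-3-nitrobenzoic acid (10 mol %), Cs2CO3 (20 mol %), allyl acetate, THF, 100 °C
Reagents that add atoms: allyl acetate, C=CCOC(C)=O
Why: Krische transfer-hydrogenative allylation, in which the cyclometallated π-allyl iridium C,O-benzoate dehydrogenates only the primary alcohol to 3 and allylates it in situ under control of the chiral bisphosphine, setting C5 as (S) while the secondary alcohol is left alone.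

Step 3
Reactants: 4 (4S,8S)-2-methylundeca-1,10-diene-4,8-diol
Product: 5 (4S,8S)-4,8-bis(PMBO)-2-methylundeca-1,10-diene
Conditions: NaH, PMBCl, Bu4NI (cat.), DMF/THF, 0 °C to rt
Reagents that add atoms: 4-methoxybenzyl chloride, COc1ccc(CCl)cc1
Why: Williamson etherification of both secondary alkoxides; the C9 PMB ether is the β-alkoxy director that step 13 relies on.

Step 4
Reactants: 5 (4S,8S)-4,8-bis(PMBO)-2-methylundeca-1,10-diene
Product: 6 (3S,7S)-3,7-bis(PMBO)-9-oxodecanal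
Conditions: O3, CH2Cl2/MeOH, NaHCO3, Sudan red 7B, −78 °C; then Me2S, −78 °C to rt
Reagents that add atoms: ozone, [O-][O+]=O
Why: Ozonolysis with reductive work-up cleaves both alkenes at once, the monosubstituted one to the C3 aldehyde and the 1,1-disubstituted one to the C11 methyl ketone, so the two chain ends become different; stopping at the indicator end point spares the PMB rings.

Step 5
Reactants: 6 (3S,7S)-3,7-bis(PMBO)-9-oxodecanal; 7 (4S)-4-benzyl-3-butanoyloxazolidin-2-one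
Product: 9 (4S)-4-benzyl-3-[(2S,3R,5S,9S)-2-ethyl-3-hydroxy-5,9-bis(PMBO)-11-oxododecanoyl]oxazolidin-2-one, via Z-boron enolate 8 (not isolated)
Conditions: 7 (1.2 equiv), Bu2BOTf (1.1 equiv), i-Pr2NEt, CH2Cl2, −78 to 0 °C; then 6, −78 to 0 °C; pH 7 buffer, MeOH, H2O2
Reagents that add atoms: none
Why: Evans syn aldol through a Zimmerman–Traxler chair in which the benzyl group of the (S)-auxiliary shields one enolate face, giving the 2,3-syn (2S,3R) adduct; the aldehyde reacts far faster than the methyl ketone and no free Bu2BOTf is left to enolise the ketone.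

Step 6
Reactants: 9 (the aldol adduct of step 5)
Product: 10 (4S)-4-benzyl-3-[(2S,3R,5S,9S)-3-(TBSO)-2-ethyl-5,9-bis(PMBO)-11-oxododecanoyl]oxazolidin-2-one
Conditions: TBSOTf, 2,6-lutidine, CH2Cl2, −78 °C
Reagents that add atoms: tert-butyldimethylsilyl triflate, CC(C)(C)[Si](C)(C)OS(=O)(=O)C(F)(F)F
Why: Silylation of the secondary alcohol at −78 °C is much faster than silyl enol ether formation from the methyl ketone with the weak base 2,6-lutidine, and it blocks retro-aldol cleavage later.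

Step 7
Reactants: 11 (2E)-4,4-dimethoxybut-2-enal
Product: 12 (1E,3E)-1-iodo-5,5-dimethoxypenta-1,3-diene
Conditions: CrCl2 (6 equiv), CHI3 (2 equiv), THF, 0 °C to rt
Reagents that add atoms: iodoform, IC(I)I
Why: Takai olefination, in which the geminal dichromium species from CHI3 adds to the aldehyde and eliminates to the E-vinyl iodide; the acetal is inert.

Step 8
Reactants: 12 (1E,3E)-1-iodo-5,5-dimethoxypenta-1,3-diene
Product: 13 (2E,4E)-5-iodopenta-2,4-dienal
Conditions: TsOH·H2O (cat.), acetone/H2O (9:1), rt, dark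
Reagents that add atoms: water, O
Why: Acid-catalysed acetal hydrolysis unmasks the aldehyde, and the conjugated E,E-iododiene keeps its geometry.

Step 9
Reactants: 13 (2E,4E)-5-iodopenta-2,4-dienal; 14 (4S)-4-benzyl-3-propanoyloxazolidin-2-one
Product: 16 (4S)-4-benzyl-3-[(2S,3R,4E,6E)-3-hydroxy-7-iodo-2-methylhepta-4,6-dienoyl]oxazolidin-2-one, via Z-boron enolate 15 (not isolated)
Conditions: 14, Bu2BOTf, i-Pr2NEt, CH2Cl2, −78 to 0 °C; then 13, −78 to 0 °C; pH 7 buffer, MeOH, H2O2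
Reagents that add atoms: none
Why: Evans syn aldol (1,2-addition to the dienal) through the same auxiliary-controlled chair transition state as in step 5, setting the C14 methyl and C15 hydroxyl syn with the (14R,15R) configuration of the target.

Step 10
Reactants: 16 (the aldol adduct of step 9)
Product: 17 (4S)-4-benzyl-3-[(2S,3R,4E,6E)-3-(TBSO)-7-iodo-2-methylhepta-4,6-dienoyl]oxazolidin-2-one
Conditions: TBSOTf, 2,6-lutidine, CH2Cl2, −78 to 0 °C
Reagents that add atoms: tert-butyldimethylsilyl triflate, CC(C)(C)[Si](C)(C)OS(=O)(=O)C(F)(F)F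
Why: Silylation protects the allylic C15 carbinol and prevents retro-aldol before the auxiliary is removed.

Step 11
Reactants: 17 (the silyl ether of step 10)
Product: 18 (2R,3R,4E,6E)-3-(TBSO)-7-iodo-2-methylhepta-4,6-dien-1-ol
Conditions: LiBH4, MeOH (1 equiv), THF, 0 °C
Reagents that add atoms: none
Why: Reductive cleavage of the N-acyl oxazolidinone by hydride attack at the exocyclic carbonyl gives the primary alcohol without touching the vinyl iodide or the silyl ether.

Step 12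
Reactants: 18 (the alcohol of step 11)
Product: 19 (2S,3R,4E,6E)-3-(TBSO)-7-iodo-2-methylhepta-4,6-dienal
Conditions: Dess–Martin periodinane, NaHCO3, CH2Cl2, 0 °C to rt
Reagents that add atoms: none
Why: Dess–Martin oxidation under buffered non-basic conditions gives the α-methyl aldehyde without epimerising C14; it is used at once.

Step 13
Reactants: 10 (C1–C12 methyl ketone of step 6); 19 (C13–C19 aldehyde of step 12)
Product: 21 (4S)-4-benzyl-3-[(2S,3R,5S,9S,13R,14R,15R,16E,18E)-3,15-bis(TBSO)-2-ethyl-13-hydroxy-19-iodo-5,9-bis(PMBO)-14-methyl-11-oxononadeca-16,18-dienoyl]oxazolidin-2-one, via boron enolate 20 (not isolated)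
Conditions: 10 (1.2 equiv), Cy2BCl, Et3N, Et2O, −78 to 0 °C; then 19, −78 to −20 °C; MeOH, pH 7 buffer, H2O2, 0 °C
Reagents that add atoms: none
Why: 1,5-anti boron aldol, in which Cy2BCl/Et3N enolises only the methyl side of the ketone (the hindered imide is not enolised) and the β-PMBO group at C9 steers the boat-like transition state so that the new C13 carbinol forms 1,5-anti to C9, i.e. (13R); this enolate control is expected to override the weak Felkin bias of the α-methyl aldehyde.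

Step 14
Reactants: 21 (the β-hydroxy ketone of step 13)
Product: 22 (4S)-4-benzyl-3-[(2S,3R,5S,9S,11R,13R,14R,15R,16E,18E)-3,15-bis(TBSO)-2-ethyl-11,13-dihydroxy-19-iodo-5,9-bis(PMBO)-14-methylnonadeca-16,18-dienoyl]oxazolidin-2-one
Conditions: Me4NBH(OAc)3, MeCN/AcOH (1:1), −30 to −20 °C
Reagents that add atoms: none
Why: Evans–Saksena reduction, in which acetoxy exchange with the C13 hydroxyl and intramolecular hydride delivery through a chair transition state give the 1,3-anti diol, placing C11 anti to C13 and therefore syn to C9 (the descriptor at C11 reads R here only because of the PMB ether).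

Step 15
Reactants: 22 (the anti diol of step 14)
Product: 23 (4S)-4-benzyl-3-[(2S,3R,5S,9S,11S,13R,14R,15R,16E,18E)-3,11,13,15-tetrakis(TBSO)-2-ethyl-19-iodo-5,9-bis(PMBO)-14-methylnonadeca-16,18-dienoyl]oxazolidin-2-one
Conditions: TBSOTf, 2,6-lutidine, CH2Cl2, −78 to 0 °C
Reagents that add atoms: tert-butyldimethylsilyl triflate, CC(C)(C)[Si](C)(C)OS(=O)(=O)C(F)(F)F
Why: Silylation of both diol hydroxyls, so that no neighbouring free hydroxyl can trap the benzylic cation as a cyclic acetal in step 16.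

Step 16
Reactants: 23 (the tetrasilyl ether of step 15)
Product: 24 (4S)-4-benzyl-3-[(2S,3R,5S,9S,11S,13R,14R,15R,16E,18E)-3,11,13,15-tetrakis(TBSO)-2-ethyl-5,9-dihydroxy-19-iodo-14-methylnonadeca-16,18-dienoyl]oxazolidin-2-one
Conditions: DDQ, CH2Cl2/pH 7 buffer (10:1), 0 °C; crude diol carried directly into step 17
Reagents that add atoms: none
Why: Oxidative PMB cleavage by DDQ (hydride abstraction at the electron-rich benzylic position, then hydrolysis of the oxocarbenium ion), to which silyl ethers, the imide and the iododiene are inert; the buffered medium and immediate resilylation should keep the C5 hydroxyl from lactonising onto the hindered imide carbonyl.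

Step 17
Reactants: 24 (the C5,C9 diol of step 16)
Product: 25 (4S)-4-benzyl-3-[(2S,3R,5S,9S,11S,13R,14R,15R,16E,18E)-3,5,9,11,13,15-hexakis(TBSO)-2-ethyl-19-iodo-14-methylnonadeca-16,18-dienoyl]oxazolidin-2-one
Conditions: TBSOTf, 2,6-lutidine, CH2Cl2, −78 to 0 °C
Reagents that add atoms: tert-butyldimethylsilyl triflate, CC(C)(C)[Si](C)(C)OS(=O)(=O)C(F)(F)F
Why: Silylation brings all six hydroxyls to one fluoride-labile protecting group for a single final deprotection.

Step 18
Reactants: 25 (the hexasilylated imide of step 17)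
Product: 27 (2S,3R,5S,9S,11S,13R,14R,15R,16E,18E)-3,5,9,11,13,15-hexakis(TBSO)-2-ethyl-19-iodo-14-methylnonadeca-16,18-dienoic acid, via peroxy acid 26 (not isolated)
Conditions: LiOH·H2O, 30% H2O2, THF/H2O (3:1), 0 °C to rt; Na2SO3; 1 M HCl to pH 4
Reagents that add atoms: hydrogen peroxide, OO
Why: Hydroperoxide (an α-effect nucleophile) attacks the exocyclic imide carbonyl selectively, sulfite reduces the peroxy acid 26, and the mild conditions leave C2, the silyl ethers and the iododiene intact.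

Step 19
Reactants: 28 (E)-1,2-dichloroethene; 29 ethynyltrimethylsilane
Product: 30 (E)-1,6-bis(trimethylsilyl)hex-3-ene-1,5-diyne
Conditions: 29 (2.2 equiv in all), Pd(PPh3)4 (5 mol %), CuI (10 mol %), n-BuNH2, benzene, rt
Reagents that add atoms: ethynyltrimethylsilane (the second equivalent), C#C[Si](C)(C)C
Why: Twofold Sonogashira coupling with retention of the E geometry of the dichloroalkene, in which one molecule of the alkyne replaces each chlorine and the first alkynylation activates the second C–Cl bond toward oxidative addition.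

Step 20
Reactants: 30 (E)-1,6-bis(trimethylsilyl)hex-3-ene-1,5-diyne
Product: 31 (E)-hex-3-ene-1,5-diyne
Conditions: K2CO3 (cat.), MeOH, rt; carried on as a solution
Reagents that add atoms: none
Why: Methanolysis of the two C(sp)–Si bonds by catalytic methoxide.

Step 21
Reactants: 31 (E)-hex-3-ene-1,5-diyne
Product: 32 (1E,3E,5E)-1,6-bis(tributylstannyl)hexa-1,3,5-triene
Conditions: Bu3SnH (2.2 equiv), AIBN (cat.), benzene, 80 °C
Reagents that add atoms: tributyltin hydride, CCCC[SnH](CCCC)CCCC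
Why: Radical hydrostannation, in which the stannyl radical adds to the terminal carbon of each alkyne and reversible addition–elimination under prolonged heating should equilibrate the new double bonds to the favoured E geometry.

Step 22
Reactants: 32 (the bis-stannyl triene of step 21); 33 (2R,3R)-2,3-dimethyloxirane
Product: 35 (2R,3R,4E,6E,8E)-3-methyl-9-(tributylstannyl)nona-4,6,8-trien-2-ol, via trienyllithium 34 (not isolated)
Conditions: 32 (1.3 equiv), MeLi (1.0 equiv), THF, −78 °C; then BF3·OEt2, 33, −78 °C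
Reagents that add atoms: none
Why: Tin–lithium exchange with one equivalent of MeLi gives 34 with retention of geometry, and BF3-promoted SN2 opening of the epoxide inverts the attacked carbon; because the epoxide is C2-symmetric either carbon gives the same (2R,3R) product with methyl and hydroxyl syn.

Step 23
Reactants: 27 (the acid of step 18); 35 (the stannyl trienol of step 22)
Product: 37 (2R,3R,4E,6E,8E)-3-methyl-9-(tributylstannyl)nona-4,6,8-trien-2-yl (2S,3R,5S,9S,11S,13R,14R,15R,16E,18E)-3,5,9,11,13,15-hexakis(TBSO)-2-ethyl-19-iodo-14-methylnonadeca-16,18-dienoate, via mixed anhydride 36 (not isolated)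
Conditions: 27, 2,4,6-trichlorobenzoyl chloride, Et3N, THF, rt; then 35, DMAP, toluene, rt
Reagents that add atoms: none
Why: Yamaguchi esterification, in which DMAP attacks the less hindered aliphatic carbonyl of 36 and the acylpyridinium acylates the hindered C27 alcohol under neutral conditions that the stannane tolerates; no stereocentre is touched.

Step 24
Reactants: 37 (the seco ester of step 23)
Product: 38 (3S,4R,6S,10S,12S,14R,15R,16R,17E,19E,21E,23E,25E,27R,28R)-4,6,10,12,14,16-hexakis(TBSO)-3-ethyl-15,27,28-trimethyl-1-oxacyclooctacosa-17,19,21,23,25-pentaen-2-one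
Conditions: Pd2(dba)3·CHCl3 (20 mol %), AsPh3 (1.6 equiv), i-Pr2NEt, degassed DMF/THF (1:1), 1 mM (slow addition of 37), rt, dark
Reagents that add atoms: none
Why: Zerovalent palladium inserts into the C19–I bond of the dienyl iodide, the C20 trienylstannane terminus transmetallates from tin to palladium within the same molecule, and reductive elimination forms the C19–C20 σ-bond, each elementary step retaining alkene geometry. The closest known reaction type is the Stille macrocyclisation of ω-stannyl vinyl iodides used to close polyene macrolides and macrolactams. One ring is closed, the 28-membered lactone, by end-to-end sp2–sp2 coupling of the two chain termini of the seco ester. No stereocentre is created; the E geometry of the C18=C19 and C20=C21 bonds is already present in the iodide and the stannane and is carried into the product unchanged. The step needs cyclisation to win over oligomerisation, protodestannylation and homocoupling; this is secured by high dilution with slow addition, the rigid all-E diene and triene termini, the silyl-clad polyol chain that favours folded conformers, and the weakly donating AsPh3 ligand that speeds transmetallation under neutral conditions at room temperature.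

Step 25
Reactants: 38 (the hexasilylated macrolide of step 24)
Product: 39 (3S,4R,6S,10S,12S,14R,15R,16R,17E,19E,21E,23E,25E,27R,28R)-3-ethyl-4,6,10,12,14,16-hexahydroxy-15,27,28-trimethyl-1-oxacyclooctacosa-17,19,21,23,25-pentaen-2-one (the target)
Conditions: HF·pyridine, pyridine, THF, 0 °C to rt, polypropylene vessel, dark
Reagents that add atoms: none
Why: Fluoride-mediated cleavage of the six Si–O bonds with pyridine-buffered HF·pyridine, strong enough for secondary TBS ethers yet mild enough for the pentaene and the allylic C15 alcohol.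

**Compound list**

1 | tetrahydro-2H-pyran-2-ol | OC1CCCCO1 | starting material
2 | (5S)-7-methyloct-7-ene-1,5-diol | OCCCC[C@H](O)CC(C)=C | intermediate
3 | (5S)-5-hydroxy-7-methyloct-7-enal | O=CCCC[C@H](O)CC(C)=C | intermediate (not isolated)
4 | (4S,8S)-2-methylundeca-1,10-diene-4,8-diol | C=CC[C@@H](O)CCC[C@H](O)CC(C)=C | intermediate
5 | (4S,8S)-4,8-bis(PMBO)-2-methylundeca-1,10-diene | C=CC[C@@H](OCc1ccc(OC)cc1)CCC[C@H](OCc2ccc(OC)cc2)CC(C)=C | intermediate
6 | (3S,7S)-3,7-bis(PMBO)-9-oxodecanal | O=CC[C@@H](OCc1ccc(OC)cc1)CCC[C@H](OCc2ccc(OC)cc2)CC(C)=O | intermediate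
7 | (4S)-4-benzyl-3-butanoyloxazolidin-2-one | CCCC(=O)N1[C@@H](Cc2ccccc2)COC1=O | starting material
8 | Z-dibutylboron enolate of 7 | CC/C=C(\OB(CCCC)CCCC)N1[C@@H](Cc2ccccc2)COC1=O | intermediate (not isolated)
9 | (4S)-4-benzyl-3-[(2S,3R,5S,9S)-2-ethyl-3-hydroxy-5,9-bis(PMBO)-11-oxododecanoyl]oxazolidin-2-one | CC[C@H](C(=O)N1[C@@H](Cc2ccccc2)COC1=O)[C@H](O)C[C@@H](OCc3ccc(OC)cc3)CCC[C@H](OCc4ccc(OC)cc4)CC(C)=O | intermediate
10 | (4S)-4-benzyl-3-[(2S,3R,5S,9S)-3-(TBSO)-2-ethyl-5,9-bis(PMBO)-11-oxododecanoyl]oxazolidin-2-one | CC[C@H](C(=O)N1[C@@H](Cc2ccccc2)COC1=O)[C@H](O[Si](C)(C)C(C)(C)C)C[C@@H](OCc3ccc(OC)cc3)CCC[C@H](OCc4ccc(OC)cc4)CC(C)=O | intermediate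
11 | (2E)-4,4-dimethoxybut-2-enal | COC(OC)/C=C/C=O | starting material
12 | (1E,3E)-1-iodo-5,5-dimethoxypenta-1,3-diene | COC(OC)/C=C/C=C/I | intermediate
13 | (2E,4E)-5-iodopenta-2,4-dienal | O=C/C=C/C=C/I | intermediate
14 | (4S)-4-benzyl-3-propanoyloxazolidin-2-one | CCC(=O)N1[C@@H](Cc2ccccc2)COC1=O | starting material
15 | Z-dibutylboron enolate of 14 | C/C=C(\OB(CCCC)CCCC)N1[C@@H](Cc2ccccc2)COC1=O | intermediate (not isolated)
16 | (4S)-4-benzyl-3-[(2S,3R,4E,6E)-3-hydroxy-7-iodo-2-methylhepta-4,6-dienoyl]oxazolidin-2-one | C[C@H](C(=O)N1[C@@H](Cc2ccccc2)COC1=O)[C@H](O)/C=C/C=C/I | intermediate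
17 | (4S)-4-benzyl-3-[(2S,3R,4E,6E)-3-(TBSO)-7-iodo-2-methylhepta-4,6-dienoyl]oxazolidin-2-one | C[C@H](C(=O)N1[C@@H](Cc2ccccc2)COC1=O)[C@H](O[Si](C)(C)C(C)(C)C)/C=C/C=C/I | intermediate
18 | (2R,3R,4E,6E)-3-(TBSO)-7-iodo-2-methylhepta-4,6-dien-1-ol | OC[C@@H](C)[C@H](O[Si](C)(C)C(C)(C)C)/C=C/C=C/I | intermediate
19 | (2S,3R,4E,6E)-3-(TBSO)-7-iodo-2-methylhepta-4,6-dienal | O=C[C@@H](C)[C@H](O[Si](C)(C)C(C)(C)C)/C=C/C=C/I | intermediate
20 | dicyclohexylboron enolate of 10 (C11=C12 enol borinate) | CC[C@H](C(=O)N1[C@@H](Cc2ccccc2)COC1=O)[C@H](O[Si](C)(C)C(C)(C)C)C[C@@H](OCc3ccc(OC)cc3)CCC[C@H](OCc4ccc(OC)cc4)CC(=C)OB(C5CCCCC5)C6CCCCC6 | intermediate (not isolated)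
21 | (4S)-4-benzyl-3-[(2S,3R,5S,9S,13R,14R,15R,16E,18E)-3,15-bis(TBSO)-2-ethyl-13-hydroxy-19-iodo-5,9-bis(PMBO)-14-methyl-11-oxononadeca-16,18-dienoyl]oxazolidin-2-one | CC[C@H](C(=O)N1[C@@H](Cc2ccccc2)COC1=O)[C@H](O[Si](C)(C)C(C)(C)C)C[C@@H](OCc3ccc(OC)cc3)CCC[C@H](OCc4ccc(OC)cc4)CC(=O)C[C@@H](O)[C@@H](C)[C@H](O[Si](C)(C)C(C)(C)C)/C=C/C=C/I | intermediate
22 | (4S)-4-benzyl-3-[(2S,3R,5S,9S,11R,13R,14R,15R,16E,18E)-3,15-bis(TBSO)-2-ethyl-11,13-dihydroxy-19-iodo-5,9-bis(PMBO)-14-methylnonadeca-16,18-dienoyl]oxazolidin-2-one | CC[C@H](C(=O)N1[C@@H](Cc2ccccc2)COC1=O)[C@H](O[Si](C)(C)C(C)(C)C)C[C@@H](OCc3ccc(OC)cc3)CCC[C@H](OCc4ccc(OC)cc4)C[C@H](O)C[C@@H](O)[C@@H](C)[C@H](O[Si](C)(C)C(C)(C)C)/C=C/C=C/I | intermediate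
23 | (4S)-4-benzyl-3-[(2S,3R,5S,9S,11S,13R,14R,15R,16E,18E)-3,11,13,15-tetrakis(TBSO)-2-ethyl-19-iodo-5,9-bis(PMBO)-14-methylnonadeca-16,18-dienoyl]oxazolidin-2-one | CC[C@H](C(=O)N1[C@@H](Cc2ccccc2)COC1=O)[C@H](O[Si](C)(C)C(C)(C)C)C[C@@H](OCc3ccc(OC)cc3)CCC[C@H](OCc4ccc(OC)cc4)C[C@H](O[Si](C)(C)C(C)(C)C)C[C@@H](O[Si](C)(C)C(C)(C)C)[C@@H](C)[C@H](O[Si](C)(C)C(C)(C)C)/C=C/C=C/I | intermediate
24 | (4S)-4-benzyl-3-[(2S,3R,5S,9S,11S,13R,14R,15R,16E,18E)-3,11,13,15-tetrakis(TBSO)-2-ethyl-5,9-dihydroxy-19-iodo-14-methylnonadeca-16,18-dienoyl]oxazolidin-2-one | CC[C@H](C(=O)N1[C@@H](Cc2ccccc2)COC1=O)[C@H](O[Si](C)(C)C(C)(C)C)C[C@@H](O)CCC[C@H](O)C[C@H](O[Si](C)(C)C(C)(C)C)C[C@@H](O[Si](C)(C)C(C)(C)C)[C@@H](C)[C@H](O[Si](C)(C)C(C)(C)C)/C=C/C=C/I | intermediate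
25 | (4S)-4-benzyl-3-[(2S,3R,5S,9S,11S,13R,14R,15R,16E,18E)-3,5,9,11,13,15-hexakis(TBSO)-2-ethyl-19-iodo-14-methylnonadeca-16,18-dienoyl]oxazolidin-2-one | CC[C@H](C(=O)N1[C@@H](Cc2ccccc2)COC1=O)[C@H](O[Si](C)(C)C(C)(C)C)C[C@@H](O[Si](C)(C)C(C)(C)C)CCC[C@H](O[Si](C)(C)C(C)(C)C)C[C@H](O[Si](C)(C)C(C)(C)C)C[C@@H](O[Si](C)(C)C(C)(C)C)[C@@H](C)[C@H](O[Si](C)(C)C(C)(C)C)/C=C/C=C/I | intermediate
26 | peroxy acid corresponding to 27 | CC[C@H](C(=O)OO)[C@H](O[Si](C)(C)C(C)(C)C)C[C@@H](O[Si](C)(C)C(C)(C)C)CCC[C@H](O[Si](C)(C)C(C)(C)C)C[C@H](O[Si](C)(C)C(C)(C)C)C[C@@H](O[Si](C)(C)C(C)(C)C)[C@@H](C)[C@H](O[Si](C)(C)C(C)(C)C)/C=C/C=C/I | intermediate (not isolated)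
27 | (2S,3R,5S,9S,11S,13R,14R,15R,16E,18E)-3,5,9,11,13,15-hexakis(TBSO)-2-ethyl-19-iodo-14-methylnonadeca-16,18-dienoic acid | CC[C@H](C(=O)O)[C@H](O[Si](C)(C)C(C)(C)C)C[C@@H](O[Si](C)(C)C(C)(C)C)CCC[C@H](O[Si](C)(C)C(C)(C)C)C[C@H](O[Si](C)(C)C(C)(C)C)C[C@@H](O[Si](C)(C)C(C)(C)C)[C@@H](C)[C@H](O[Si](C)(C)C(C)(C)C)/C=C/C=C/I | intermediate
28 | (E)-1,2-dichloroethene | Cl/C=C/Cl | starting material
29 | ethynyltrimethylsilane | C#C[Si](C)(C)C | starting material
30 | (E)-1,6-bis(trimethylsilyl)hex-3-ene-1,5-diyne | C[Si](C)(C)C#C/C=C/C#C[Si](C)(C)C | intermediate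
31 | (E)-hex-3-ene-1,5-diyne | C#C/C=C/C#C | intermediate
32 | (1E,3E,5E)-1,6-bis(tributylstannyl)hexa-1,3,5-triene | CCCC[Sn](CCCC)(CCCC)/C=C/C=C/C=C/[Sn](CCCC)(CCCC)CCCC | intermediate
33 | (2R,3R)-2,3-dimethyloxirane (trans-2,3-epoxybutane) | C[C@H]1O[C@@H]1C | starting material
34 | [(1E,3E,5E)-6-(tributylstannyl)hexa-1,3,5-trien-1-yl]lithium | [Li]/C=C/C=C/C=C/[Sn](CCCC)(CCCC)CCCC | intermediate (not isolated)
35 | (2R,3R,4E,6E,8E)-3-methyl-9-(tributylstannyl)nona-4,6,8-trien-2-ol | C[C@@H](O)[C@H](C)/C=C/C=C/C=C/[Sn](CCCC)(CCCC)CCCC | intermediate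
36 | mixed anhydride of 27 with 2,4,6-trichlorobenzoic acid | CC[C@H](C(=O)OC(=O)c1c(Cl)cc(Cl)cc1Cl)[C@H](O[Si](C)(C)C(C)(C)C)C[C@@H](O[Si](C)(C)C(C)(C)C)CCC[C@H](O[Si](C)(C)C(C)(C)C)C[C@H](O[Si](C)(C)C(C)(C)C)C[C@@H](O[Si](C)(C)C(C)(C)C)[C@@H](C)[C@H](O[Si](C)(C)C(C)(C)C)/C=C/C=C/I | intermediate (not isolated)
37 | (2R,3R,4E,6E,8E)-3-methyl-9-(tributylstannyl)nona-4,6,8-trien-2-yl (2S,3R,5S,9S,11S,13R,14R,15R,16E,18E)-3,5,9,11,13,15-hexakis(TBSO)-2-ethyl-19-iodo-14-methylnonadeca-16,18-dienoate | CC[C@H](C(=O)O[C@H](C)[C@H](C)/C=C/C=C/C=C/[Sn](CCCC)(CCCC)CCCC)[C@H](O[Si](C)(C)C(C)(C)C)C[C@@H](O[Si](C)(C)C(C)(C)C)CCC[C@H](O[Si](C)(C)C(C)(C)C)C[C@H](O[Si](C)(C)C(C)(C)C)C[C@@H](O[Si](C)(C)C(C)(C)C)[C@@H](C)[C@H](O[Si](C)(C)C(C)(C)C)/C=C/C=C/I | intermediate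
38 | (3S,4R,6S,10S,12S,14R,15R,16R,17E,19E,21E,23E,25E,27R,28R)-4,6,10,12,14,16-hexakis(TBSO)-3-ethyl-15,27,28-trimethyl-1-oxacyclooctacosa-17,19,21,23,25-pentaen-2-one | CC[C@@H]1C(=O)O[C@H](C)[C@H](C)/C=C/C=C/C=C/C=C/C=C/[C@@H](O[Si](C)(C)C(C)(C)C)[C@H](C)[C@H](O[Si](C)(C)C(C)(C)C)C[C@@H](O[Si](C)(C)C(C)(C)C)C[C@@H](O[Si](C)(C)C(C)(C)C)CCC[C@H](O[Si](C)(C)C(C)(C)C)C[C@H]1O[Si](C)(C)C(C)(C)C | intermediate
39 | (3S,4R,6S,10S,12S,14R,15R,16R,17E,19E,21E,23E,25E,27R,28R)-3-ethyl-4,6,10,12,14,16-hexahydroxy-15,27,28-trimethyl-1-oxacyclooctacosa-17,19,21,23,25-pentaen-2-one | CC[C@@H]1C(=O)O[C@H](C)[C@H](C)/C=C/C=C/C=C/C=C/C=C/[C@@H](O)[C@H](C)[C@H](O)C[C@@H](O)C[C@@H](O)CCC[C@H](O)C[C@H]1O | target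

**Totals**

Total step count: 25. Longest linear sequence: 15 steps (steps 1–6, 13–18 and 23–25; the sequence 7–12, 13–18, 23–25 is equally long).

**Steps most likely to fail, with fallbacks**

1. Step 24 (macrocyclisation). Intermolecular coupling to oligomers, protodestannylation of the trienylstannane, or light- and palladium-induced E/Z scrambling of the growing pentaene may outrun ring closure. Fallback: close the same C19–C20 bond by a tin-free Heck macrocyclisation. Setting out from 35, protodestannylation (CF3CO2H, CH2Cl2, −40 °C) would give (2R,3R,4E,6E)-3-methylnona-4,6,8-trien-2-ol F1. The Yamaguchi protocol of step 23 with acid 27 would then give the tin-free seco ester F2, which carries a terminal triene and the C19 dienyl iodide. Heck cyclisation (Pd(OAc)2, K2CO3, Bu4NCl, DMF, 60 °C, high dilution) would add the C19 dienylpalladium to the terminal C20 methylene, and syn β-hydride elimination toward the conjugated chain would give the E C20=C21 bond. The route is rejoined at 38.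

2. Step 13 (fragment-uniting aldol). The 1,5-anti preference of the enolate opposes the Felkin preference of the α-methyl aldehyde, so facial selectivity at C13 may erode; the aldehyde may also epimerise at C14. Fallback: an open-transition-state Mukaiyama aldol controlled by the aldehyde, whose β-PMB ether imposes 1,3-anti induction toward unhindered enol silanes. Setting out from 16 and 10, adduct 16 would be converted with 4-methoxybenzyl trichloroacetimidate and TfOH (cat.) into the C15 PMB ether of the aldol adduct F3. LiBH4 would give the PMB-protected iododienol F4, and Dess–Martin oxidation the PMB-protected iododienal F5. Ketone 10 would be converted (LiN(SiMe3)2, Me3SiCl, THF, −78 °C, internal quench) into the trimethylsilyl enol ether F6, the hindered C2–H of the imide being expected to react more slowly than the methyl group. BF3·OEt2 at −78 °C would unite F5 and F6 to the C15-PMBO β-hydroxy ketone F7. Me4NBH(OAc)3 would give the C15-PMBO anti diol F8, and TBSOTf the tris-silyl ether with three PMB ethers F9. DDQ would remove all three PMB groups to give the C5,C9,C15 triol F10, and TBSOTf would return to the route at 25.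

3. Step 22 (trienylstannane alcohol). Tin–lithium exchange may not stop cleanly at the mono-lithio stage, opening of the 1,2-disubstituted epoxide may be sluggish, and the Lewis acid may degrade the stannyl triene. Fallback: build the triene by olefination from the same epoxide, which also makes steps 19–21 unnecessary. Setting out from 33, copper-catalysed opening with vinylmagnesium bromide (CuI cat., THF, −20 °C) would give (2R,3R)-3-methylpent-4-en-2-ol F11. TBSCl/imidazole would give its silyl ether F12, and ozonolysis (O3, then PPh3) would give (2S,3R)-3-(TBSO)-2-methylbutanal F13. Two successive Wittig homologations with (triphenylphosphoranylidene)acetaldehyde would give (2E,4R,5R)-5-(TBSO)-4-methylhex-2-enal F14 and then (2E,4E,6R,7R)-7-(TBSO)-6-methylocta-2,4-dienal F15. Takai-type stannyl olefination with (dibromomethyl)tributylstannane F16 (from CH2Br2, LiN(i-Pr)2 and Bu3SnCl) and CrCl2/LiI in DMF/THF would give the silyl ether of the stannyl trienol F17. Bu4NF would return to the route at 35.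

**Further compounds**

F1 | step 24 | (2R,3R,4E,6E)-3-methylnona-4,6,8-trien-2-ol | C[C@@H](O)[C@H](C)/C=C/C=C/C=C
F2 | step 24 | (2R,3R,4E,6E)-3-methylnona-4,6,8-trien-2-yl ester of acid 27 (tin-free seco ester) | CC[C@H](C(=O)O[C@H](C)[C@H](C)/C=C/C=C/C=C)[C@H](O[Si](C)(C)C(C)(C)C)C[C@@H](O[Si](C)(C)C(C)(C)C)CCC[C@H](O[Si](C)(C)C(C)(C)C)C[C@H](O[Si](C)(C)C(C)(C)C)C[C@@H](O[Si](C)(C)C(C)(C)C)[C@@H](C)[C@H](O[Si](C)(C)C(C)(C)C)/C=C/C=C/I
F3 | step 13 | C15 PMB ether of aldol adduct 16 | C[C@H](C(=O)N1[C@@H](Cc2ccccc2)COC1=O)[C@H](OCc3ccc(OC)cc3)/C=C/C=C/I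
F4 | step 13 | (2R,3R,4E,6E)-7-iodo-3-(PMBO)-2-methylhepta-4,6-dien-1-ol | OC[C@@H](C)[C@H](OCc1ccc(OC)cc1)/C=C/C=C/I
F5 | step 13 | (2S,3R,4E,6E)-7-iodo-3-(PMBO)-2-methylhepta-4,6-dienal | O=C[C@@H](C)[C@H](OCc1ccc(OC)cc1)/C=C/C=C/I
F6 | step 13 | trimethylsilyl enol ether of ketone 10 | CC[C@H](C(=O)N1[C@@H](Cc2ccccc2)COC1=O)[C@H](O[Si](C)(C)C(C)(C)C)C[C@@H](OCc3ccc(OC)cc3)CCC[C@H](OCc4ccc(OC)cc4)CC(=C)O[Si](C)(C)C
F7 | step 13 | C15-PMBO β-hydroxy ketone (C15-PMBO analogue of 21) | CC[C@H](C(=O)N1[C@@H](Cc2ccccc2)COC1=O)[C@H](O[Si](C)(C)C(C)(C)C)C[C@@H](OCc3ccc(OC)cc3)CCC[C@H](OCc4ccc(OC)cc4)CC(=O)C[C@@H](O)[C@@H](C)[C@H](OCc5ccc(OC)cc5)/C=C/C=C/I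
F8 | step 13 | C15-PMBO anti diol (C15-PMBO analogue of 22) | CC[C@H](C(=O)N1[C@@H](Cc2ccccc2)COC1=O)[C@H](O[Si](C)(C)C(C)(C)C)C[C@@H](OCc3ccc(OC)cc3)CCC[C@H](OCc4ccc(OC)cc4)C[C@H](O)C[C@@H](O)[C@@H](C)[C@H](OCc5ccc(OC)cc5)/C=C/C=C/I
F9 | step 13 | C3,C11,C13-tris-TBS ether with PMB ethers at C5, C9 and C15 | CC[C@H](C(=O)N1[C@@H](Cc2ccccc2)COC1=O)[C@H](O[Si](C)(C)C(C)(C)C)C[C@@H](OCc3ccc(OC)cc3)CCC[C@H](OCc4ccc(OC)cc4)C[C@H](O[Si](C)(C)C(C)(C)C)C[C@@H](O[Si](C)(C)C(C)(C)C)[C@@H](C)[C@H](OCc5ccc(OC)cc5)/C=C/C=C/I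
F10 | step 13 | C5,C9,C15 triol with TBS ethers at C3, C11 and C13 | CC[C@H](C(=O)N1[C@@H](Cc2ccccc2)COC1=O)[C@H](O[Si](C)(C)C(C)(C)C)C[C@@H](O)CCC[C@H](O)C[C@H](O[Si](C)(C)C(C)(C)C)C[C@@H](O[Si](C)(C)C(C)(C)C)[C@@H](C)[C@H](O)/C=C/C=C/I
F11 | step 22 | (2R,3R)-3-methylpent-4-en-2-ol | C[C@@H](O)[C@H](C)C=C
F12 | step 22 | TBS ether of F11 | C[C@@H](O[Si](C)(C)C(C)(C)C)[C@H](C)C=C
F13 | step 22 | (2S,3R)-3-(TBSO)-2-methylbutanal | C[C@@H](O[Si](C)(C)C(C)(C)C)[C@H](C)C=O
F14 | step 22 | (2E,4R,5R)-5-(TBSO)-4-methylhex-2-enal | C[C@@H](O[Si](C)(C)C(C)(C)C)[C@H](C)/C=C/C=O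
F15 | step 22 | (2E,4E,6R,7R)-7-(TBSO)-6-methylocta-2,4-dienal | C[C@@H](O[Si](C)(C)C(C)(C)C)[C@H](C)/C=C/C=C/C=O
F16 | step 22 | (dibromomethyl)tributylstannane | CCCC[Sn](CCCC)(CCCC)C(Br)Br
F17 | step 22 | TBS ether of 35 | C[C@@H](O[Si](C)(C)C(C)(C)C)[C@H](C)/C=C/C=C/C=C/[Sn](CCCC)(CCCC)CCCC
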